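**Retrosynthetic overview**
1. Target 19 ⇒ open-chain (11S,12E)-11-hydroperoxy-7α-hydroxy-15,16-dial 18; the seven-membered peroxyhemiacetal ring closes last.
2. 18 ⇒ α-silylperoxy aldehyde 13 + formyl ylide 16 (E-selective Wittig); 13 ⇒ aldehyde 11 (silyl enol ether + singlet oxygen).
3. 11 ⇒ bicyclic ester 6 (one-carbon homologation; SeO2 allylic hydroxylation for the 7α-OH).
4. 6 ⇒ acyclic (silylmethyl)trienoate 5: ring A and ring B close together in an enantioselective proton-initiated bicyclisation ended by the allylsilane, which sets C5, C9, C10 and the exocyclic alkene.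
5. 5 ⇒ methyl acetoacetate + geranyl bromide. Ring order: A and B together, then the dioxepine.

Assumption: labdane numbering is used in the names, and the (R)-configured chiral acid of step 3 is taken to give the natural 5S,10S series as it does in ambrox-type cyclisations (otherwise its mirror image is used).

**Route**

Step 1
Reactants: 1 methyl acetoacetate; 2 geranyl bromide
Product: 3 methyl (6E)-7,11-dimethyl-3-oxododeca-6,10-dienoate
Conditions: NaH, THF, 0 °C; n-BuLi, 0 °C; then 2, 0 °C to rt; aq. HCl
Reagents that add atoms: none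
Why: Weiler dianion alkylation, in which the acetoacetate dianion reacts only at its terminal carbon with the allylic bromide in an SN2 reaction and no stereocentre is formed.

Step 2
Reactants: 3 methyl (6E)-7,11-dimethyl-3-oxododeca-6,10-dienoate
Product: 5 methyl (2Z,6E)-7,11-dimethyl-3-[(trimethylsilyl)methyl]dodeca-2,6,10-trienoate, via Z enol phosphate 4 (not isolated)
Conditions: NaH, Et2O, 0 °C; ClP(O)(OEt)2, 0 °C to rt; then Ni(acac)2 (5 mol %), Me3SiCH2MgCl, Et2O/THF, 0 °C to rt
Reagents that add atoms: (trimethylsilyl)methylmagnesium chloride, C[Si](C)(C)C[Mg]Cl; diethyl chlorophosphate, CCOP(=O)(Cl)OCC (its atoms are carried only by 4)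
Why: The chelated sodium enolate is O-phosphorylated to the Z enol phosphate, and nickel-catalysed Kumada-type cross-coupling replaces the phosphate with retention of alkene geometry, so the CH2SiMe3 group ends cis to the ester.

Step 3
Reactants: 5 methyl (2Z,6E)-7,11-dimethyl-3-[(trimethylsilyl)methyl]dodeca-2,6,10-trienoate
Product: 6 methyl (1S,4aS,8aS)-5,5,8a-trimethyl-2-methylidenedecahydronaphthalene-1-carboxylate (methyl drim-8(12)-en-11-oate; 5α-H, 9α-H, 10β-CH3)
Conditions: (R)-2'-[(2-fluorobenzyl)oxy]-1,1'-binaphthalen-2-ol (1.5 equiv), SnCl4 (1.5 equiv), toluene, −78 °C, 48 h; aq. NaHCO3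
Reagents that add atoms: none
Why: Proposed new method: the chiral Lewis acid-assisted Brønsted acid protonates the terminal trisubstituted alkene enantioselectively (the enoate-conjugated allylsilane is too electron-poor to be protonated), the cation closes ring A and ring B through a chair–chair transition state, and the ester α-carbon (C9) traps the C10 cation with loss of Me3Si+ to leave the exocyclic C8=C17 alkene, which sets 5α-H, 10β-CH3 and 9α-H (equatorial ester) in one operation; the closest known reactions are the SnCl4-promoted cyclisation of (silylmethyl)enoates of this kind to racemic products and the enantioselective biomimetic polyene cyclisation with the same chiral acid.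

Step 4
Reactants: 6 methyl (1S,4aS,8aS)-5,5,8a-trimethyl-2-methylidenedecahydronaphthalene-1-carboxylate
Product: 9 ethyl 2-[(1S,4aS,8aS)-5,5,8a-trimethyl-2-methylidenedecahydronaphthalen-1-yl]acetate (ethyl 13,14,15,16-tetranorlabd-8(17)-en-12-oate), via dibromomethyl ketone 7 (not isolated), via lithium ynolate 8 (not isolated)
Conditions: CH2Br2, lithium 2,2,6,6-tetramethylpiperidide, THF, −78 °C; then n-BuLi, −78 °C to rt; then HCl in EtOH, 0 °C
Reagents that add atoms: dibromomethane, BrCBr; ethanol, CCO
Why: Kowalski ester homologation, in which LiCHBr2 adds to the ester, bromine–lithium exchange on the dibromo ketone enolate makes C9 migrate with retention to give the ynolate, and acidic ethanol gives the one-carbon-longer ester without touching the C9 stereocentre.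

Step 5
Reactants: 9 ethyl 2-[(1S,4aS,8aS)-5,5,8a-trimethyl-2-methylidenedecahydronaphthalen-1-yl]acetate
Product: 10 ethyl 2-[(1R,3R,4aS,8aS)-3-hydroxy-5,5,8a-trimethyl-2-methylidenedecahydronaphthalen-1-yl]acetate (ethyl 7α-hydroxy-13,14,15,16-tetranorlabd-8(17)-en-12-oate)
Conditions: SeO2 (0.3 equiv), t-BuOOH, CH2Cl2, 0 °C to rt
Reagents that add atoms: tert-butyl hydroperoxide, CC(C)(C)OO (terminal oxidant; the oxygen is passed on through SeO2, O=[Se]=O)
Why: Sharpless SeO2/t-BuOOH allylic hydroxylation, in which the ene reaction removes the axial 7α-H and the [2,3]-sigmatropic shift of the allylseleninic acid returns oxygen to C7 on the α face, giving the axial 7α-alcohol (7R) and restoring the 8(17)-alkene as known for labd-8(17)-enes.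

Step 6
Reactants: 10 ethyl 7α-hydroxy-13,14,15,16-tetranorlabd-8(17)-en-12-oate
Product: 11 2-[(1R,3R,4aS,8aS)-3-hydroxy-5,5,8a-trimethyl-2-methylidenedecahydronaphthalen-1-yl]acetaldehyde (7α-hydroxy-13,14,15,16-tetranorlabd-8(17)-en-12-al)
Conditions: i-Bu2AlH (2.2 equiv), CH2Cl2, −78 °C; aq. potassium sodium tartrate
Reagents that add atoms: none
Why: Partial ester reduction, in which the unhindered ethyl ester stops at the aluminium hemiacetal at −78 °C (one equivalent is used up by the free alcohol) and gives the aldehyde on work-up with no stereocentre affected.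

Step 7
Reactants: 11 7α-hydroxy-13,14,15,16-tetranorlabd-8(17)-en-12-al
Product: 12 (11Z)-7α,12-bis(triethylsilyloxy)-13,14,15,16-tetranorlabda-8(17),11-diene
Conditions: Et3SiOTf, Et3N, CH2Cl2, −78 to 0 °C
Reagents that add atoms: triethylsilyl trifluoromethanesulfonate, CC[Si](CC)(CC)OS(=O)(=O)C(F)(F)F
Why: Soft enolisation with silyl triflate and amine turns the aldehyde into its silyl enol ether (mainly Z) and silylates the 7α-alcohol in the same operation.

Step 8
Reactants: 12 (11Z)-7α,12-bis(triethylsilyloxy)-13,14,15,16-tetranorlabda-8(17),11-diene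
Product: 13 (11R)-7α-(triethylsilyloxy)-11-(triethylsilylperoxy)-13,14,15,16-tetranorlabd-8(17)-en-12-al
Conditions: O2, tetraphenylporphyrin (1 mol %), visible light, CH2Cl2, −78 °C
Reagents that add atoms: dioxygen, O=O
Why: Silatropic ene reaction of singlet oxygen, a known route to α-silylperoxy carbonyl compounds, in which oxygen adds to C11 and the silyl group shifts to the peroxy oxygen; in the conformer with H9 eclipsing the enol ether, oxygen is expected to enter anti to the quaternary C10, which gives the required C11 configuration, and the minor epimer is removed by chromatography.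

Step 9
Reactants: 14 [2-(1,3-dioxolan-2-yl)ethyl]triphenylphosphonium bromide
Product: 16 3-(1,3-dioxolan-2-yl)-2-(triphenyl-λ5-phosphanylidene)propanal, via non-stabilised ylide 15 (not isolated)
Conditions: KOt-Bu, THF, 0 °C; then HCO2Et, 0 °C to rt
Reagents that add atoms: ethyl formate, CCOC=O
Why: Ylide acylation, in which the non-stabilised ylide is C-formylated by ethyl formate and the released ethoxide deprotonates the acylphosphonium salt to the stabilised formyl ylide.

Step 10
Reactants: 13 (11R)-7α-(triethylsilyloxy)-11-(triethylsilylperoxy)-13,14,15,16-tetranorlabd-8(17)-en-12-al; 16 3-(1,3-dioxolan-2-yl)-2-(triphenyl-λ5-phosphanylidene)propanal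
Product: 17 (11S,12E)-15,15-(ethylenedioxy)-7α-(triethylsilyloxy)-11-(triethylsilylperoxy)labda-8(17),12-dien-16-al
Conditions: toluene, 60 °C
Reagents that add atoms: none
Why: Wittig olefination with a stabilised α-formyl ylide gives the E enal (CHO trans to C11) under thermodynamic control, and α-peroxy aldehydes are known to tolerate neutral stabilised ylides.

Step 11
Reactants: 17 (11S,12E)-15,15-(ethylenedioxy)-7α-(triethylsilyloxy)-11-(triethylsilylperoxy)labda-8(17),12-dien-16-al
Product: 19 (5S,7R,9R,10S,11S,15S)-11,15-epidioxy-7α,15-dihydroxylabda-8(17),12-dien-16-al (CNP0269954.1), via open-chain hydroperoxy dial 18 (not isolated)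
Conditions: 1 M aq. HCl, THF, 0 °C to rt
Reagents that add atoms: water, O
Why: Acid-mediated deprotection and peroxyhemiacetal formation, in which both silyl groups and the dioxolane are cleaved and the 11-hydroperoxide adds to the freed C15 aldehyde (cis to C11 across the E alkene) to close the seven-membered ring; C15 is under thermodynamic control through reversible ring opening, with the 15S epimer taken as the more stable one.

**Compound list**
1 | methyl acetoacetate | CC(=O)CC(=O)OC | starting material
2 | geranyl bromide, (2E)-1-bromo-3,7-dimethylocta-2,6-diene | CC(C)=CCC/C(C)=C/CBr | starting material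
3 | methyl (6E)-7,11-dimethyl-3-oxododeca-6,10-dienoate | COC(=O)CC(=O)CC/C=C(\C)CCC=C(C)C | intermediate
4 | methyl (2Z,6E)-3-[(diethoxyphosphoryl)oxy]-7,11-dimethyldodeca-2,6,10-trienoate | COC(=O)/C=C(/CC/C=C(\C)CCC=C(C)C)OP(=O)(OCC)OCC | intermediate (not isolated)
5 | methyl (2Z,6E)-7,11-dimethyl-3-[(trimethylsilyl)methyl]dodeca-2,6,10-trienoate | COC(=O)/C=C(/CC/C=C(\C)CCC=C(C)C)C[Si](C)(C)C | intermediate
6 | methyl (1S,4aS,8aS)-5,5,8a-trimethyl-2-methylidenedecahydronaphthalene-1-carboxylate | C=C1CC[C@H]2C(C)(C)CCC[C@]2(C)[C@H]1C(=O)OC | intermediate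
7 | 2,2-dibromo-1-[(1S,4aS,8aS)-5,5,8a-trimethyl-2-methylidenedecahydronaphthalen-1-yl]ethan-1-one | C=C1CC[C@H]2C(C)(C)CCC[C@]2(C)[C@H]1C(=O)C(Br)Br | intermediate (not isolated)
8 | lithium ynolate (C9–C≡C–OLi on the bicyclic core of 6) | C=C1CC[C@H]2C(C)(C)CCC[C@]2(C)[C@H]1C#C[O-].[Li+] | intermediate (not isolated)
9 | ethyl 2-[(1S,4aS,8aS)-5,5,8a-trimethyl-2-methylidenedecahydronaphthalen-1-yl]acetate | C=C1CC[C@H]2C(C)(C)CCC[C@]2(C)[C@H]1CC(=O)OCC | intermediate
10 | ethyl 2-[(1R,3R,4aS,8aS)-3-hydroxy-5,5,8a-trimethyl-2-methylidenedecahydronaphthalen-1-yl]acetate | C=C1[C@H](O)C[C@H]2C(C)(C)CCC[C@]2(C)[C@H]1CC(=O)OCC | intermediate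
11 | 2-[(1R,3R,4aS,8aS)-3-hydroxy-5,5,8a-trimethyl-2-methylidenedecahydronaphthalen-1-yl]acetaldehyde | C=C1[C@H](O)C[C@H]2C(C)(C)CCC[C@]2(C)[C@H]1CC=O | intermediate
12 | (11Z)-7α,12-bis(triethylsilyloxy)-13,14,15,16-tetranorlabda-8(17),11-diene | C=C1[C@H](O[Si](CC)(CC)CC)C[C@H]2C(C)(C)CCC[C@]2(C)[C@H]1/C=C\O[Si](CC)(CC)CC | intermediate
13 | (11R)-7α-(triethylsilyloxy)-11-(triethylsilylperoxy)-13,14,15,16-tetranorlabd-8(17)-en-12-al | C=C1[C@H](O[Si](CC)(CC)CC)C[C@H]2C(C)(C)CCC[C@]2(C)[C@H]1[C@@H](OO[Si](CC)(CC)CC)C=O | intermediate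
14 | [2-(1,3-dioxolan-2-yl)ethyl]triphenylphosphonium bromide | [Br-].C1COC(CC[P+](c2ccccc2)(c2ccccc2)c2ccccc2)O1 | starting material
15 | [2-(1,3-dioxolan-2-yl)ethylidene]triphenylphosphorane | C1COC(CC=P(c2ccccc2)(c2ccccc2)c2ccccc2)O1 | intermediate (not isolated)
16 | 3-(1,3-dioxolan-2-yl)-2-(triphenyl-λ5-phosphanylidene)propanal | O=CC(CC1OCCO1)=P(c1ccccc1)(c1ccccc1)c1ccccc1 | intermediate
17 | (11S,12E)-15,15-(ethylenedioxy)-7α-(triethylsilyloxy)-11-(triethylsilylperoxy)labda-8(17),12-dien-16-al | C=C1[C@H](O[Si](CC)(CC)CC)C[C@H]2C(C)(C)CCC[C@]2(C)[C@H]1[C@@H](OO[Si](CC)(CC)CC)/C=C(/C=O)CC1OCCO1 | intermediate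
18 | (11S,12E)-11-hydroperoxy-7α-hydroxylabda-8(17),12-diene-15,16-dial | C=C1[C@H](O)C[C@H]2C(C)(C)CCC[C@]2(C)[C@H]1[C@@H](OO)/C=C(/C=O)CC=O | intermediate (not isolated)
19 | (5S,7R,9R,10S,11S,15S)-11,15-epidioxy-7α,15-dihydroxylabda-8(17),12-dien-16-al | C=C1[C@H](O)C[C@H]2C(C)(C)CCC[C@]2(C)[C@H]1[C@@H]1C=C(C=O)C[C@@H](O)OO1 | target

**Step count and risks**
Total step count: 11. Longest linear sequence: 10 (steps 1–8, 10 and 11; step 9 makes the ylide).

Most likely to fail, step 3. The enantioselectivity of the bicyclisation is untested for this terminator (80–90 % ee is hoped for, to be raised by recrystallising 10), the ester may bind the tin acid, and protodesilylation may compete. The fallback takes the absolute configuration from an epoxide instead of from the acid; it sets out from 5 and comes back at 6. The terminal alkene of 5 is epoxidised with the Shi ketone enantiomer that gives the 10S oxirane (KHSO5, K2CO3, MeCN/H2O, 0 °C), giving methyl (2Z,6E)-9-[(2S)-3,3-dimethyloxiran-2-yl]-7-methyl-3-[(trimethylsilyl)methyl]nona-2,6-dienoate F1. MeAlCl2 (CH2Cl2, −78 °C) opens the epoxide, and the same allylsilane-terminated closure of ring A and ring B gives methyl 3β-hydroxydrim-8(12)-en-11-oate F2. The alcohol is converted into its S-methyl xanthate F3 (NaH, CS2, MeI) and removed with Bu3SnH/AIBN (toluene, 80 °C) to give 6.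

Second, step 8. The enol ether may give a dioxetane and cleave, or oxygen may enter on the wrong face at C11; the facial preference is a conformational prediction, not a known result. The fallback puts the C11 face under catalyst control; it sets out from 11 and comes back at 13. Singlet oxygen (O2, tetraphenylporphyrin, light, DMF, 0 °C) is added to the enamine formed from 11 and a proline-derived secondary amine, with the catalyst enantiomer chosen to match the C11 face. This gives (11R)-11-hydroperoxy-7α-hydroxy-13,14,15,16-tetranorlabd-8(17)-en-12-al F4, which is silylated at once on both oxygen functions (Et3SiOTf, 2,6-lutidine, CH2Cl2, −78 °C) to give 13.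

Third, step 10. The hindered α-silylperoxy aldehyde may react slowly with the α-substituted ylide or lose the peroxide by base-induced elimination. The fallback olefinates before oxygenation; it sets out from 11 and comes back at 18. Compound 11 and ylide 16 (toluene, 80 °C) give (12E)-15,15-(ethylenedioxy)-7α-hydroxylabda-8(17),12-dien-16-al F5. Et3SiOTf/Et3N gives the silyl dienol ether (11E,13(16)E)-15,15-(ethylenedioxy)-7α,16-bis(triethylsilyloxy)labda-8(17),11,13(16)-triene F6. Singlet oxygen adds across C11 and C16 in a [4+2] cycloaddition to give the (11S)-11,16-epidioxy-15,15-(ethylenedioxy)-7α,16-bis(triethylsilyloxy)labda-8(17),12-diene F7. Aqueous HCl in THF removes the silyl groups and the acetal, the hemiperoxyacetal opens to the 12Z hydroperoxy enal, and acid-catalysed Z-to-E equilibration of the enal leads to 18, which closes to 19. This last equilibration is itself unproven.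

**Further compounds**
F1 | step 3 | methyl (2Z,6E)-9-[(2S)-3,3-dimethyloxiran-2-yl]-7-methyl-3-[(trimethylsilyl)methyl]nona-2,6-dienoate | COC(=O)/C=C(/CC/C=C(\C)CC[C@@H]1OC1(C)C)C[Si](C)(C)C
F2 | step 3 | methyl 3β-hydroxydrim-8(12)-en-11-oate | C=C1CC[C@H]2C(C)(C)[C@@H](O)CC[C@]2(C)[C@H]1C(=O)OC
F3 | step 3 | methyl 3β-[(methylsulfanyl)carbothioyloxy]drim-8(12)-en-11-oate | C=C1CC[C@H]2C(C)(C)[C@@H](OC(=S)SC)CC[C@]2(C)[C@H]1C(=O)OC
F4 | step 8 | (11R)-11-hydroperoxy-7α-hydroxy-13,14,15,16-tetranorlabd-8(17)-en-12-al | C=C1[C@H](O)C[C@H]2C(C)(C)CCC[C@]2(C)[C@H]1[C@@H](OO)C=O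
F5 | step 10 | (12E)-15,15-(ethylenedioxy)-7α-hydroxylabda-8(17),12-dien-16-al | C=C1[C@H](O)C[C@H]2C(C)(C)CCC[C@]2(C)[C@H]1C/C=C(/C=O)CC1OCCO1
F6 | step 10 | (11E,13(16)E)-15,15-(ethylenedioxy)-7α,16-bis(triethylsilyloxy)labda-8(17),11,13(16)-triene | C=C1[C@H](O[Si](CC)(CC)CC)C[C@H]2C(C)(C)CCC[C@]2(C)[C@H]1/C=C/C(CC1OCCO1)=C/O[Si](CC)(CC)CC
F7 | step 10 | (11S)-11,16-epidioxy-15,15-(ethylenedioxy)-7α,16-bis(triethylsilyloxy)labda-8(17),12-diene (mixture at C16) | C=C1[C@H](O[Si](CC)(CC)CC)C[C@H]2C(C)(C)CCC[C@]2(C)[C@H]1[C@@H]1C=C(CC3OCCO3)C(O[Si](CC)(CC)CC)OO1
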